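With the ring numbered C1 (O, isopropyl), C2H2, C3H=, C4(CH3), C5H2, C6H2, everything rests on the homoallylic tertiary carbinol array O–C1–C2H2–C3H=. An enantioselective three-component conjunctive cross-coupling forms, in one operation, bond C6–C1 (1,2-shift of a 3-methylbut-3-enyl group from boron to carbon) and bond C2–C3 (alkene CH2 to a vinyl group), and sets the fully substituted C1 as a tertiary boronic ester. Its precursor is an achiral boron ate complex of an α-isopropylvinyl boronate and a homoallyl Grignard reagent. Oxidation, ring-closing metathesis to (R)-terpinen-4-ol and acylation of a diprenylphenol-derived aryllithium complete the route.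

Key step: step 3

Remark (assumption): the facial sense of the palladium catalyst with the α-isopropyl alkenyl boronate is taken by analogy with α-methyl alkenyl boronates. The ligand meant is the antipode of the Mandyphos-type ligand 1,1′-bis[bis(4-methoxy-3,5-dimethylphenyl)phosphino]-2,2′-bis[α-(dimethylamino)benzyl]ferrocene that delivers (S)-9. This is to be confirmed by chiral GC comparison of 11 with commercial (R)-terpinen-4-ol used only as an analytical reference.

Step 1
Reactants: 1 3-methylbutan-2-one
Product: 3 3-methylbut-1-en-2-yl trifluoromethanesulfonate, via lithium enolate 2 (not isolated)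
Conditions: LiN(iPr)2 (LDA), THF, −78 °C; then PhNTf2, −78 °C → rt
Reagents that add atoms: N-phenylbis(trifluoromethanesulfonimide), O=S(=O)(N(c1ccccc1)S(=O)(=O)C(F)(F)F)C(F)(F)F
Why: Kinetic deprotonation by the hindered amide base takes the CH3 proton, and O-sulfonylation of the terminal enolate should give the less substituted alkenyl triflate (enol triflate formation).

Step 2
Reactants: 3 3-methylbut-1-en-2-yl trifluoromethanesulfonate
Product: 4 4,4,5,5-tetramethyl-2-(3-methylbut-1-en-2-yl)-1,3,2-dioxaborolane
Conditions: B2pin2, PdCl2(PPh3)2 (3 mol %), PPh3, KOPh, toluene, 50 °C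
Reagents that add atoms: bis(pinacolato)diboron, CC1(C)OB(OC1(C)C)B1OC(C)(C)C(C)(C)O1
Why: Miyaura borylation (oxidative addition of the alkenyl triflate to zerovalent palladium, phenoxide-assisted transmetallation with the diboron reagent, reductive elimination) should give the 1,1-disubstituted alkenyl boronate with the alkene position unchanged.

Step 3
Reactants: 4 4,4,5,5-tetramethyl-2-(3-methylbut-1-en-2-yl)-1,3,2-dioxaborolane; 5 4-bromo-2-methylbut-1-ene; 6 bromoethene (vinyl bromide)
Product: 10 (4R)-7-methyl-4-(propan-2-yl)octa-1,7-dien-4-ol, via (3-methylbut-3-en-1-yl)magnesium bromide 7 (not isolated), via bromomagnesium boronate complex 8 (not isolated), via tertiary boronic ester 9 (not isolated)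
Conditions: 5, Mg, THF, rt; add to 4, THF, 0 °C → rt; then 6, Pd(OAc)2 (2 mol %), Mandyphos-type ferrocenyl diphosphine (2.4 mol %), NaOTf, THF, 60 °C; then 3 M NaOH, 30% H2O2, 0 °C → rt
Reagents that add atoms: hydrogen peroxide, OO
Why: Conjunctive cross-coupling, whose closest known type is the enantioselective synthesis of tertiary boronic esters from α-substituted alkenyl boron ate complexes: zerovalent palladium inserts into the C–Br bond of 6, the cationic vinyl–palladium species binds the alkene of 8 and triggers anti 1,2-migration of the 3-methylbut-3-enyl group from boron to the isopropyl-bearing carbon (future bond C6–C1), and reductive elimination joins the former alkene CH2 to the vinyl carbon (future bond C2–C3). No ring is closed in this step; both new bonds become ring bonds when step 4 closes the cyclohexene at C3=C4. The C1 stereocentre is set by the chiral diphosphine on palladium, which selects one enantiotopic face of the 1,1-disubstituted alkenyl boronate, and it is carried into the carbinol by stereoretentive boron-to-oxygen oxidation. The step needs the metallate shift to win over direct Suzuki-type transmetallation, which the wide-bite-angle ferrocenyl diphosphine and the triflate additive (halide scavenger) should secure. Only the alkyl group can migrate, since the pinacol oxygens do not, and the alkyl–palladium intermediate has no β-hydrogen on the quaternary carbon, so β-hydride elimination cannot compete.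

Step 4
Reactants: 10 (4R)-7-methyl-4-(propan-2-yl)octa-1,7-dien-4-ol
Product: 11 (1R)-4-methyl-1-(propan-2-yl)cyclohex-3-en-1-ol, (R)-terpinen-4-ol
Conditions: second-generation Grubbs catalyst RuCl2(=CHPh)(PCy3)(H2IMes) (2 mol %), CH2Cl2 (0.01 M), 40 °C
Reagents that add atoms: none
Why: Ring-closing metathesis of the 1,7-diene should join the monosubstituted and the 1,1-disubstituted alkene into the trisubstituted C3=C4 ring alkene with loss of ethene, a six-ring closure that a free tertiary alcohol tolerates and that leaves C1 untouched.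

Step 5
Reactants: 11 (1R)-4-methyl-1-(propan-2-yl)cyclohex-3-en-1-ol
Product: 13 (1R)-4-methyl-1-(propan-2-yl)cyclohex-3-en-1-yl 1H-imidazole-1-carboxylate, via lithium alkoxide 12 (not isolated)
Conditions: n-BuLi, THF, −78 → 0 °C; then 1,1′-carbonyldiimidazole, 0 °C → rt
Reagents that add atoms: 1,1′-carbonyldiimidazole, O=C(n1ccnc1)n1ccnc1
Why: Acyl transfer, in which the lithium tert-alkoxide attacks carbonyldiimidazole and expels one imidazolide, should give the tert-alkyl imidazole carboxylate (an analogue of N-Boc-imidazole) without breaking the C1–O bond.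

Step 6
Reactants: 14 4-bromophenol; 15 1-bromo-3-methylbut-2-ene (prenyl bromide)
Product: 17 4-bromo-2,6-bis(3-methylbut-2-en-1-yl)phenol, via monoprenylated phenol 16 (not isolated)
Conditions: NaH (2.2 equiv), toluene, 0 °C → rt; 15 (2.2 equiv)
Reagents that add atoms: none
Why: Ortho C-allylation of a sodium phenoxide in a non-polar solvent, where the tight ion pair shields oxygen and directs the primary allylic halide to the ortho carbons, should run twice in one flask because the para position is blocked by bromine.

Step 7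
Reactants: 17 4-bromo-2,6-bis(3-methylbut-2-en-1-yl)phenol; 13 (1R)-4-methyl-1-(propan-2-yl)cyclohex-3-en-1-yl 1H-imidazole-1-carboxylate
Product: 19 (1R)-4-methyl-1-(propan-2-yl)cyclohex-3-en-1-yl 4-hydroxy-3,5-bis(3-methylbut-2-en-1-yl)benzoate, via dilithiated phenol 18 (not isolated)
Conditions: t-BuLi (3.1 equiv), THF, −78 °C; then 13, −78 → −40 °C; aq. NH4Cl
Reagents that add atoms: none
Why: Bromine–lithium exchange on the lithium phenoxide gives an aryllithium that is acylated by the alkoxycarbonyl imidazole (ester synthesis from an organolithium and an activated carbonic acid derivative), and the para-phenoxide should make the product ester too electron-rich for a second addition.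

Compound list
1 | 3-methylbutan-2-one | CC(=O)C(C)C | starting material
2 | lithium 3-methylbut-1-en-2-olate | [Li+].[O-]C(=C)C(C)C | intermediate
3 | 3-methylbut-1-en-2-yl trifluoromethanesulfonate | C=C(OS(=O)(=O)C(F)(F)F)C(C)C | intermediate
4 | 4,4,5,5-tetramethyl-2-(3-methylbut-1-en-2-yl)-1,3,2-dioxaborolane | C=C(B1OC(C)(C)C(C)(C)O1)C(C)C | intermediate
5 | 4-bromo-2-methylbut-1-ene | C=C(C)CCBr | starting material
6 | bromoethene | C=CBr | starting material
7 | (3-methylbut-3-en-1-yl)magnesium bromide | C=C(C)CC[Mg]Br | intermediate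
8 | bromomagnesium (3-methylbut-1-en-2-yl)(3-methylbut-3-en-1-yl)(pinacolato)borate | C=C(C(C)C)[B-]1(CCC(C)=C)OC(C)(C)C(C)(C)O1.[Mg+]Br | intermediate
9 | 4,4,5,5-tetramethyl-2-[(4S)-7-methyl-4-(propan-2-yl)octa-1,7-dien-4-yl]-1,3,2-dioxaborolane | CC1(C)OB(OC1(C)C)[C@@](CCC(C)=C)(C(C)C)CC=C | intermediate
10 | (4R)-7-methyl-4-(propan-2-yl)octa-1,7-dien-4-ol | O[C@@](CCC(C)=C)(C(C)C)CC=C | intermediate
11 | (1R)-4-methyl-1-(propan-2-yl)cyclohex-3-en-1-ol | O[C@@]1(C(C)C)CC=C(C)CC1 | intermediate
12 | lithium (1R)-4-methyl-1-(propan-2-yl)cyclohex-3-en-1-olate | [Li+].[O-][C@@]1(C(C)C)CC=C(C)CC1 | intermediate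
13 | (1R)-4-methyl-1-(propan-2-yl)cyclohex-3-en-1-yl 1H-imidazole-1-carboxylate | O=C(O[C@@]1(C(C)C)CC=C(C)CC1)n1ccnc1 | intermediate
14 | 4-bromophenol | Oc1ccc(Br)cc1 | starting material
15 | 1-bromo-3-methylbut-2-ene | CC(C)=CCBr | starting material
16 | 4-bromo-2-(3-methylbut-2-en-1-yl)phenol | CC(C)=CCc1cc(Br)ccc1O | intermediate
17 | 4-bromo-2,6-bis(3-methylbut-2-en-1-yl)phenol | CC(C)=CCc1cc(Br)cc(CC=C(C)C)c1O | intermediate
18 | lithium 4-lithio-2,6-bis(3-methylbut-2-en-1-yl)phenolate | [Li]c1cc(CC=C(C)C)c([O-])c(CC=C(C)C)c1.[Li+] | intermediate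
19 | (1R)-4-methyl-1-(propan-2-yl)cyclohex-3-en-1-yl 4-hydroxy-3,5-bis(3-methylbut-2-en-1-yl)benzoate | CC(C)=CCc1cc(C(=O)O[C@@]2(C(C)C)CC=C(C)CC2)cc(CC=C(C)C)c1O | target

Total steps: 7. Longest linear sequence: 6 steps (steps 1, 2, 3, 4, 5, 7).

Steps most likely to fail

Step 3. The metallate shift onto the isopropyl-bearing alkene carbon may be slow, so that direct alkenyl transfer to palladium or protodeboronation takes over, and facial discrimination by the catalyst may be incomplete. The fallback sets out from 3 and returns at 10; here the stereocentre comes from reagent-controlled epoxidation of a 2-substituted allylic alcohol, and no later step touches its C–O bond. Triflate 3 is methoxycarbonylated (Pd(OAc)2, PPh3, CO, MeOH, Et3N, DMF) to methyl 3-methyl-2-methylidenebutanoate F1, which iBu2AlH reduces to 3-methyl-2-methylidenebutan-1-ol F2. Sharpless asymmetric epoxidation (Ti(OiPr)4, D-(−)-diisopropyl tartrate, t-BuOOH, 4 Å sieves, CH2Cl2, −20 °C) should give [(2R)-2-(propan-2-yl)oxiran-2-yl]methanol F3. Vinylmagnesium bromide with CuI opens the epoxide CH2 to (2R)-2-(propan-2-yl)pent-4-ene-1,2-diol F4. Selective tosylation of the primary hydroxyl (TsCl, pyridine) gives (2R)-2-hydroxy-2-(propan-2-yl)pent-4-en-1-yl 4-methylbenzenesulfonate F5, which K2CO3 in MeOH closes to (2R)-2-(prop-2-en-1-yl)-2-(propan-2-yl)oxirane F6. 2-Methylallylmagnesium chloride with CuI opens F6 at its CH2 to give 10.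

Step 7. Halogen–lithium exchange next to the phenoxide may be incomplete, and the aryllithium may add a second time to the new ester or the phenoxide may be O-acylated. The fallback sets out from 17 (with 11 as partner) and returns at 19; it replaces C-acylation by O-acylation of the tertiary alkoxide. Compound 17 is silylated (t-BuMe2SiCl, imidazole, DMF) to [4-bromo-2,6-bis(3-methylbut-2-en-1-yl)phenoxy](tert-butyl)dimethylsilane F7. Bromine–lithium exchange (t-BuLi, THF, −78 °C) and CO2 give 4-[(tert-butyldimethylsilyl)oxy]-3,5-bis(3-methylbut-2-en-1-yl)benzoic acid F8. 1-Chloro-N,N,2-trimethylprop-1-en-1-amine converts F8 under neutral conditions into 4-[(tert-butyldimethylsilyl)oxy]-3,5-bis(3-methylbut-2-en-1-yl)benzoyl chloride F9. F9 acylates lithium alkoxide 12 (from 11 and n-BuLi, THF, −78 → 0 °C) to (1R)-4-methyl-1-(propan-2-yl)cyclohex-3-en-1-yl 4-[(tert-butyldimethylsilyl)oxy]-3,5-bis(3-methylbut-2-en-1-yl)benzoate F10. Bu4NF buffered with AcOH (THF, 0 °C) then releases 19.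

Step 6. O-alkylation, incomplete or excessive alkylation, and cyclisation of the ortho-prenyl phenol to a chroman may compete with twofold ortho C-alkylation. The fallback sets out from 14 and returns at 17; it replaces phenoxide alkylation by cross-coupling. Compound 14 is iodinated at both ortho positions (I2, 30% H2O2, H2O, 50 °C) to 4-bromo-2,6-diiodophenol F11. Twofold Stille coupling with tributyl(3-methylbut-2-en-1-yl)stannane (Pd(PPh3)4, DMF, 80 °C), chemoselective for C–I over C–Br, should give 17.

Further compounds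
F1 | step 3 | methyl 3-methyl-2-methylidenebutanoate | C=C(C(=O)OC)C(C)C
F2 | step 3 | 3-methyl-2-methylidenebutan-1-ol | C=C(CO)C(C)C
F3 | step 3 | [(2R)-2-(propan-2-yl)oxiran-2-yl]methanol | O1[C@@](CO)(C(C)C)C1
F4 | step 3 | (2R)-2-(propan-2-yl)pent-4-ene-1,2-diol | O[C@@](CO)(C(C)C)CC=C
F5 | step 3 | (2R)-2-hydroxy-2-(propan-2-yl)pent-4-en-1-yl 4-methylbenzenesulfonate | O[C@@](COS(=O)(=O)c1ccc(C)cc1)(C(C)C)CC=C
F6 | step 3 | (2R)-2-(prop-2-en-1-yl)-2-(propan-2-yl)oxirane | O1[C@@](C1)(C(C)C)CC=C
F7 | step 7 | [4-bromo-2,6-bis(3-methylbut-2-en-1-yl)phenoxy](tert-butyl)dimethylsilane | CC(C)=CCc1cc(Br)cc(CC=C(C)C)c1O[Si](C)(C)C(C)(C)C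
F8 | step 7 | 4-[(tert-butyldimethylsilyl)oxy]-3,5-bis(3-methylbut-2-en-1-yl)benzoic acid | CC(C)=CCc1cc(C(=O)O)cc(CC=C(C)C)c1O[Si](C)(C)C(C)(C)C
F9 | step 7 | 4-[(tert-butyldimethylsilyl)oxy]-3,5-bis(3-methylbut-2-en-1-yl)benzoyl chloride | CC(C)=CCc1cc(C(=O)Cl)cc(CC=C(C)C)c1O[Si](C)(C)C(C)(C)C
F10 | step 7 | (1R)-4-methyl-1-(propan-2-yl)cyclohex-3-en-1-yl 4-[(tert-butyldimethylsilyl)oxy]-3,5-bis(3-methylbut-2-en-1-yl)benzoate | CC(C)=CCc1cc(C(=O)O[C@@]2(C(C)C)CC=C(C)CC2)cc(CC=C(C)C)c1O[Si](C)(C)C(C)(C)C
F11 | step 6 | 4-bromo-2,6-diiodophenol | Oc1c(I)cc(Br)cc1I
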